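A slow fade leaves the curve of E in the earlier runs in three parts: a steep rise, a knee, and a long gentle slope down from a level.

| setting | winter | midnight | flask |
|---|---|---|---|
| Q | 0.095 M | 0.095 M | 0.095 M |
| X | 1.1 equiv | 1.1 equiv | 1.10 equiv |
| Z | 2.4 mM | 3.6 mM | 4.75 mM |
| remark | run made earlier | run made earlier |  |
| time |  |  | 40 h |

- winter (time / h: E / %, Q / %): 0.667: 85.9, 11.1; 1.33: 95.4, 1.2; 2.50: 97.3, 0.9; 5.00: 94.3, 0.4; 10.0: 94.1, 0; 20.0: 91.7, 0; 40.0: 84.0, 1.8
- midnight (time / h: E / %, Q / %): 0.667: 87.0, 9.9; 1.33: 92.8, 0.5; 2.50: 94.2, 0; 5.00: 93.6, 0.1; 10.0: 91.7, 0.2; 20.0: 87.4, 0.9; 40.0: 82.6, 0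

(scatter of a reading: 1 percentage point)

- the moment within 40 h at which there is most E
- the amount of E, in percent of the Q charged, at that time

- the earlier runs were read with a standard deviation of 1 percentage point

In the winter run, E climbs at a mean 1.29 h⁻¹, in fractions of the charge, over the first 0.667 h. Q then falls at 3.36 h⁻¹. The peak readings are 97.3% in the winter run and 94.2% in the midnight run, which holds more Z than the winter run. My reckoning supposes that each Z spends one Q on something other than E. For this flask the toll is 5.00%: the Z charged as a fraction of the Q charged. The level is one minus the toll. The winter toll is 2.53% and the midnight toll 3.79%.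

Replacing each fall from level to last reading by its mean rate gives a fade of 0.00377 h⁻¹. This mean misses the midnight reading at 20.0 h by 1.8 points, with a scatter of 1 point. The knee ends when the loss of Q matches the fade of E. Running Q down from the winter reading at 3.36 h⁻¹ puts that, for this flask, at 2.05 h, with 94.3% of E. The forecast says 95% at 1.9 h, an earlier time than mine, and adds: “The peak is broad and flat”.

The flask gives 94.1% at 2.35 h.

    Q + X + E → 2 E (k = 27.3 L² mol⁻² min⁻¹)
    Q + X → E (k = 0.0644 L mol⁻¹ min⁻¹)
    E → J (k = 6.76 × 10⁻⁵ min⁻¹)
    Q + Z → G (k = 5.16 L mol⁻¹ min⁻¹)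

After 40.0 h the flask holds 5.00% of G, matching the toll of 5.00%; Z, the limiting reagent of that side step, is then down to 0% of its charge. Take the neighbouring flask with 0.057 M of Q, its Z unchanged in amount per litre. Its toll is 8.33%, so its level is 91.7%, and the fade brings that to 78.8% at 40.0 h. That flask peaks at 89.8% and ends with 8.33% of G and 78.2% of E.

The readings were generated by integration from invented constants, and the scatter is random.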